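At late times the maple readings stop rising: E stands at 6.5 % after 12.0 h and at 6.3 % after 20.0 h, a difference smaller than the scatter of 0.3 percentage points. So what to watch in this flask is how many stopping times fit into the run.

| setting | maple | flask |
|---|---|---|
| X | 20 mM | 20 mM |
| J | 30 mM | 30.0 mM |
| L | 2 mM | 2.00 mM |
| remark | the very flask that is asked about, followed so far |  |
| time |  | 50 h |
| volume of the second phase over the first |  | 2.0 |

maple run (percent of the X charged): time / h: E / % = 1.00: 0.9; 3.00: 2.8; 6.00: 4.4; 8.00: 5.0; 12.0: 6.5; 15.0: 6.3; 20.0: 6.3

(scatter of a reading: 0.3 percentage points)

- in the second phase: J; everything else is in the first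
- charges count per volume of the first phase; a concentration in a rate is the amount of a species over the volume of its own phase; every rate counts per litre of the first phase
- the earlier runs hold the two phases in the same ratio of volumes as the flask asked about

- amount of E at 50 h, in percent of the X charged
- the change that raises the amount of E at 50 h, in percent of the X charged most ("none" if none brings more than 2 percentage points) (dawn / midnight / none)
- amount of E at 50 h, in percent of the X charged, after midnight

- dawn: doubling the amount of J, all else as stated
- midnight: doubling the transfer coefficient of J, all else as stated

I average the last 3 readings to a plateau of 6.37 % and take the early slope from 2.8 % at 3.00 h. Plateau over slope gives a stopping time of 6.82 h. The stop number N, the asked time over the stopping time 7.33, counts the time constants of a first-order approach to the plateau that the run lasts. Here it is 7.33, so the gap shrinks by 3.18 powers of ten, to 0.0042 points, far below the scatter. I therefore commit to the plateau for the flask at 50 h.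

Is one number enough? My curve gives 3.72 % at 6.00 h against a reading of 4.4 %, lower by 0.68 points, which exceeds the scatter. The readings bend sooner than my stopping time, and that raises N. But N says when, not how high, so it leaves dawn and midnight open.

The forecast gives 6.5 %, dawn as the best change and 7 % after midnight, holding that “More J raises dissolved J in every scenario”.

The flask gives 6.80 %; dawn adds 5.1 points, midnight 0.0083 points, which leaves 6.81 %, so the best change is dawn.

    D → G (k = 0.416 h⁻¹)
    D + E → Q (k = 2.60 M⁻¹ h⁻¹)
    X + L → Z (k = 6.96 M⁻¹ h⁻¹)
    D ⇌ J, rate k4*([D] - [J]/K4) per volume of the first phase (partition coefficient = 0.760, kL = 3.35 h⁻¹)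
    X + D → E (k = 1.19 M⁻¹ h⁻¹)

With N at 7.33 I expected no further rise, and this flask shows 6.80 % at 500 h. The neighbouring flask is charged with 5.0 mM of X, all else held. The step X + D → E is first order in X and E is counted in percent of the X charged, so I keep N at 7.33 and expect the plateau of 6.37 % again. That flask ends at 6.87 %, with [D] at 0.00399 mM and 63 % of its X still there.

The runs stem from a simulated flask with made-up constants, and the scatter is random.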